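# Proposed total synthesis of pestalone G by a biomimetic aldol closure of ring B

## Analysis of the target

Pestalone G is a benzophenone. Ring A is hexasubstituted: C1 carries the ketone, C2 OMe, C3 Cl, C4 Me, C5 Br and C6 OH. Ring B is pentasubstituted: C1' carries the ketone, C2' CHO, C3' OH, C4' H, C5' OH and C6' the prenyl group. There is no stereocentre; the ketone lies between four ortho substituents and is twisted and shielded.

The sensitive groups are:
- the salicylaldehyde next to the diaryl ketone: a hydroxyl generated at the ketone carbon or at the C2' carbon closes onto its neighbour to a lactol, and oxidation then gives a phthalide;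
- the prenyl group ortho to the C5' phenol, which cyclises to a chroman under strong acid and rules out hydrogenation and strong oxidants;
- the aryl bromide, which is open to reductive loss and halogen-metal exchange.

The difficulty is twofold. The tetra-ortho-substituted diaryl ketone must be formed between two crowded arenes, and chlorine must be placed next to OMe while bromine is placed next to OH.

The strategy rests on the oxygenation pattern of ring B. A carboxyl-level carbon on C2', oxygen on C3' and C5', and C1' bonded to the ketone carbon make up a folded tetraketide of the orsellinate type. Ring B can therefore be closed by an aldol bond C1'-C2' from an open chain in which C1' and the ketone carbon are a vicinal diketone on a finished ring A.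

## Retrosynthetic reasoning

**19 back to 18.** The last operation only removes the two acetal protecting groups on O6 and O5'. All skeletal and redox work is done before the phenol next to the prenyl group is free. The methoxymethyl acetal is chosen because the same group directs the metalation that builds ring A.

**18 back to 17 and 16.** The C2' aldehyde is taken back to the carboxyl-level carbon held in benzodioxinone 17, so one hydride transfer at low temperature is needed. Reduction of both carbonyls to a diol and re-oxidation is avoided: an ortho-related benzylic diol closes to a lactol as soon as one alcohol is oxidised, and the lactol goes on to a phthalide. The diaryl ketone is left untouched and its steric shielding is relied on. 17 comes from 16 by capping O5', so that no metal phenoxide sits para to the carbonyl that has to accept hydride.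

**16 back to 14 (through 15).** The C1'-C2' bond is cut and ring B unfolds into an open chain. This gains the whole of ring B with every substituent in its place, and the diaryl ketone at its final oxidation level, with no oxidation after ring closure. The forward reaction must direct the α-carbon of the dioxinone onto the C1' carbonyl and not onto the three other carbonyls, then lose water and aromatise.

**14 back to 12 and 7.** The bond between C1' and C6' is cut as a Claisen acylation of dianion 13 of keto-dioxinone 12 with the ester carbonyl of arylglyoxylate 7. This divides the molecule into two pieces of similar size, each made in a few steps. The prenyl group rides in on the acyl chain of 12, so no C-prenylation of an arene is needed. The forward step must acylate at the ester of 7 and spare its ketone.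

**12 back to 10 and 9.** The C4'-C5' bond is cut as an acylation of dienolate 11 of dioxinone 10 with acid chloride 9, which comes from acid 8. The dioxinone supplies C2', C3', C4' and the masked carboxyl carbon in one commercial unit.

**7 back to 6, 3, 2 and 1.** Bromine is removed first: in 6 only one ring carbon is unsubstituted, so bromination has no regiochemical choice. The bond from C1 to the glyoxylate carbon is cut next. Aryllithium 5, made by metalation of 3 between its two oxygen substituents, is acylated by 4. Chlorine is carried through the metalation because no hydrogen is ortho to it. 3 is the protected form of 2, and 2 comes from 1 by chlorination para to the free hydroxyl. This is the one step of the ring A sequence that depends on directing effects.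

## Alternatives that were turned down

**Alternative 1:** Ring A is disconnected into a four-carbon vinylketene unit and a two-carbon alkyne.
- Forward key step: 2-chloro-3-methylcyclobut-2-en-1-one A1 is heated with methoxyalkyne A2. The propargylic carbon of A2 is the future ketone carbon, silylated and already bonded to a finished ring B. Ring opening to the chlorovinylketene, [2+2] addition to the electron-rich alkyne, 4π opening and 6π closure would give phenol A3.
- For: the cascade fixes OMe, Cl, Me and OH on ring A by its mechanism, and bromine then enters at the single open position ortho to the free phenol. On regiocontrol of ring A this plan is stronger than the chosen one, whose chlorination of 1 relies on directing effects.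
- Against: ring B must first be made as a fully substituted prenylated resorcinol with a masked aldehyde. A1 and A2 are not commercial and the ynol ether is labile. A ketene is generated at high temperature beside a prenyl alkene and three acetals. A3 holds the ketone carbon as a carbinol, so a tetra-ortho-substituted benzhydrol must later be oxidised while the aldehyde stays masked.
- Comparison: the sequence is longer and needs more oxidation-state corrections. The chosen strategy accepts one directing-effect step on ring A and in return makes ring B and the ketone in one redox-neutral closure.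

**Alternative 2:** Ring B is disconnected into a four-carbon diene (C3' to C6') and a two-carbon ynoate (C1' and C2').
- Forward key step: the prenyl-bearing 1-methoxy-1,3-bis(trimethylsilyloxy)diene A4 adds to alkynoate A5, which carries ring A on a silylated propargylic carbon. Acidic work-up would aromatise the adduct to methyl resorcylate A6.
- For: the plan is convergent, the regiochemistry follows from matched polarity, and the annulation type is well established. On the certainty of the ring-forming event it is at least equal to the chosen aldol and probably better.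
- Against: the bonding termini are crowded, namely the prenyl-substituted end of A4 and the alkyne carbon of A5 beside a bulky silyloxy(aryl)methyl group. A6 has a carbinol ortho to an ester, and on desilylation the hydroxyl should lactonise onto the ester to a 3-arylphthalide. Carbinol oxidation and ester-to-aldehyde adjustment must then be ordered around that trap.
- Comparison: the chosen strategy delivers the ketone as a ketone, and keeps the carboxyl carbon as a dioxinone that goes to the aldehyde in one hydride step with no free carbinol at any stage.

**Alternative 3:** The ring B carbocycle is built by a Michael-Claisen annulation.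
- Forward key step: dimethyl malonate A8 adds under alkoxide base to enedione A7 at the alkene carbon next to the aryl ketone. The methyl ketone enolate then closes onto a malonate ester to give cyclohexane-1,3-dione A9.
- For: the reagents are cheap and the annulation is classical, base-only chemistry. On operational simplicity this plan is stronger.
- Against: A9 is one dehydrogenation short of the arene, and that oxidation has to be done beside a prenyl alkene and an electron-rich halogenated ring. The Michael addition can go to either alkene carbon of A7. Three stereocentres are set only to be erased. A7 itself needs an enedione synthesis on a hindered aryl ketone.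
- Comparison: in the chosen chain the aromatic oxidation level is built in, so closure is followed by dehydration and no separate oxidation.

Key step: step 8

## Route

Remark: the target SMILES has no stereodescriptor, and the hindered diaryl ketone is assumed not to give separable atropisomers. 14 and 15 are racemic, and their stereocentres disappear on aromatisation.

Step 1
Reactants: 1 3-methoxy-5-methylphenol
Product: 2 4-chloro-3-methoxy-5-methylphenol
Conditions: SO2Cl2 (1.0 equiv), CH2Cl2/Et2O, 0 °C
Reagents that add atoms: sulfuryl chloride, O=S(=O)(Cl)Cl
Why: Electrophilic aromatic chlorination; the free hydroxyl is the strongest donor and directs para to C4 between OMe and Me, the same preference that turns 3,5-dimethylphenol into its 4-chloro derivative, and hydrogen bonding of the OH to ether disfavours ortho attack; minor ortho isomers would be removed by chromatography.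

Step 2
Reactants: 2 4-chloro-3-methoxy-5-methylphenol
Product: 3 2-chloro-1-methoxy-5-(methoxymethoxy)-3-methylbenzene
Conditions: MOMCl, i-Pr2NEt, CH2Cl2, 0 °C to rt
Reagents that add atoms: chloromethyl methyl ether, COCCl
Why: O-Alkylation of the phenol under amine base; the MOM acetal survives organolithium and enolate chemistry, directs the next metalation and is removable by mild acid at the end.

Step 3
Reactants: 3 2-chloro-1-methoxy-5-(methoxymethoxy)-3-methylbenzene; 4 methyl chlorooxoacetate
Product: 6 methyl 2-[3-chloro-2-methoxy-6-(methoxymethoxy)-4-methylphenyl]-2-oxoacetate, via aryllithium 5 (not isolated)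
Conditions: n-BuLi, THF, -78 to 0 °C; then cannulated into 4 (excess), THF, -78 °C
Reagents that add atoms: none
Why: Directed ortho-metalation removes the C-H flanked by OMOM and OMe through cooperative coordination of lithium, no hydrogen sits ortho to chlorine so benzyne formation is excluded, and the aryllithium is acylated at the acid chloride carbonyl of 4; inverse addition and the shielding of the new ketone by its two ortho substituents should prevent a second addition.

Step 4
Reactants: 6 methyl 2-[3-chloro-2-methoxy-6-(methoxymethoxy)-4-methylphenyl]-2-oxoacetate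
Product: 7 methyl 2-[3-bromo-5-chloro-6-methoxy-2-(methoxymethoxy)-4-methylphenyl]-2-oxoacetate
Conditions: NBS, MeCN, 0 °C to rt, dark
Reagents that add atoms: N-bromosuccinimide, O=C1CCC(=O)N1Br
Why: Electrophilic aromatic bromination at the only unsubstituted ring carbon, which is para to OMe, ortho to OMOM and methyl and meta to the acyl group; polar solvent and exclusion of light keep the reaction ionic and away from the benzylic methyl.

Step 5
Reactants: 8 5-methylhex-4-enoic acid
Product: 9 5-methylhex-4-enoyl chloride
Conditions: (COCl)2, cat. DMF, CH2Cl2, 0 °C to rt; concentrated and used crude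
Reagents that add atoms: oxalyl chloride, O=C(Cl)C(=O)Cl
Why: Acid chloride formation through the Vilsmeier-type chloroiminium species; the trisubstituted alkene should be left alone at this temperature and the volatile by-products are removed under vacuum.

Step 6
Reactants: 9 5-methylhex-4-enoyl chloride; 10 2,2,6-trimethyl-4H-1,3-dioxin-4-one
Product: 12 2,2-dimethyl-6-(6-methyl-2-oxohept-5-en-1-yl)-4H-1,3-dioxin-4-one, via lithium dienolate 11 (not isolated)
Conditions: 10 (2.2 equiv), LiN(SiMe3)2 (2.2 equiv), THF, -78 °C; then 9 (1.0 equiv), -78 °C; aq. NH4Cl
Reagents that add atoms: none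
Why: Deprotonation of the methyl group of the vinylogous ester gives the lithium dienolate, which is C-acylated at its terminal carbon by the acid chloride (vinylogous Claisen acylation); the second equivalent of dienolate absorbs the acidic proton of the product.

Step 7
Reactants: 12 2,2-dimethyl-6-(6-methyl-2-oxohept-5-en-1-yl)-4H-1,3-dioxin-4-one; 7 methyl 2-[3-bromo-5-chloro-6-methoxy-2-(methoxymethoxy)-4-methylphenyl]-2-oxoacetate
Product: 14 6-{5-[3-bromo-5-chloro-6-methoxy-2-(methoxymethoxy)-4-methylphenyl]-3-(3-methylbut-2-en-1-yl)-2,4,5-trioxopentyl}-2,2-dimethyl-4H-1,3-dioxin-4-one (racemic triketo-dioxinone), via dilithium dianion 13 (not isolated)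
Conditions: 12 (2.2 equiv), LiN(i-Pr)2 (4.5 equiv), THF, -78 °C; then 7 (1.0 equiv), -78 to -40 °C; aq. NH4Cl at -78 °C; crude product taken on at once
Reagents that add atoms: none
Why: Claisen-type C-acylation of a 1,3-dicarbonyl dianion at its more basic terminal carbon, as in dianion acylations with esters and oxalates; the ester carbonyl of 7 is activated by the neighbouring ketone while that ketone is blocked on both faces by OMe and OMOM, and the expelled methoxide leaves the product as an unreactive enolate until the cold quench.

Step 8
Reactants: 14 6-{5-[3-bromo-5-chloro-6-methoxy-2-(methoxymethoxy)-4-methylphenyl]-3-(3-methylbut-2-en-1-yl)-2,4,5-trioxopentyl}-2,2-dimethyl-4H-1,3-dioxin-4-one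
Product: 16 5-[3-bromo-5-chloro-6-methoxy-2-(methoxymethoxy)-4-methylbenzoyl]-7-hydroxy-2,2-dimethyl-6-(3-methylbut-2-en-1-yl)-4H-1,3-benzodioxin-4-one, via cyclised aldol carbinol 15 (not isolated)
Conditions: Et3N (excess), CH2Cl2, 0 °C to rt
Reagents that add atoms: none
Why: Et3N reversibly enolises 14; the dienolate formed by removing a proton from the CH2 between the dioxinone and the C5' ketone is nucleophilic at the dioxinone α-carbon (the future C2'), which adds to the C1' carbonyl in a 6-(enolexo)-exo-trig aldol closure to give carbinol 15. E1cB loss of water across C1'-C2' and enolisation of the C5' ketone with loss of the C6' hydrogen then aromatise ring B, an irreversible step that should drain the enol and hemiketal equilibria of the chain toward 16. The closest known reaction type is the amine-mediated cycloaromatisation of diketo-dioxinones to acetonide-protected resorcylates; here the acceptor ketone also carries the aroyl group, so the diaryl ketone arrives at its final oxidation level. No stereocentre is created, since the racemic C6' centre of 14 and the transient centres of 15 all become sp2. The step needs chemoselectivity among four carbonyls: C1' is the most electrophilic because the aryl ketone sits beside it, and only attack of C2' on C1' gives a six-membered ring that can aromatise. The aryl ketone is blocked on both faces by its ortho OMe and OMOM groups, which should suppress the five-membered aldol and hemiketal closures onto it. The dioxinone holds the carboxyl carbon and O3' as an acetonide, so pyrone formation by O-acylation is closed off.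

Step 9
Reactants: 16 5-[3-bromo-5-chloro-6-methoxy-2-(methoxymethoxy)-4-methylbenzoyl]-7-hydroxy-2,2-dimethyl-6-(3-methylbut-2-en-1-yl)-4H-1,3-benzodioxin-4-one
Product: 17 5-[3-bromo-5-chloro-6-methoxy-2-(methoxymethoxy)-4-methylbenzoyl]-7-(methoxymethoxy)-2,2-dimethyl-6-(3-methylbut-2-en-1-yl)-4H-1,3-benzodioxin-4-one
Conditions: MOMCl, i-Pr2NEt, CH2Cl2, 0 °C to rt
Reagents that add atoms: chloromethyl methyl ether, COCCl
Why: O-Alkylation of the only free phenol under amine base; capping O5' removes the acidic proton before the hydride step and lets both acetals fall in one final operation.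

Step 10
Reactants: 17 5-[3-bromo-5-chloro-6-methoxy-2-(methoxymethoxy)-4-methylbenzoyl]-7-(methoxymethoxy)-2,2-dimethyl-6-(3-methylbut-2-en-1-yl)-4H-1,3-benzodioxin-4-one
Product: 18 2-[3-bromo-5-chloro-6-methoxy-2-(methoxymethoxy)-4-methylbenzoyl]-6-hydroxy-4-(methoxymethoxy)-3-(3-methylbut-2-en-1-yl)benzaldehyde
Conditions: i-Bu2AlH (1.3 equiv), CH2Cl2, -78 °C; aq. potassium sodium tartrate (KNaC4H4O6)
Reagents that add atoms: none
Why: Partial reduction of a 2,2-dimethylbenzodioxinone: hydride adds once to the activated aryl-ester carbonyl, the aluminium hemiacetal persists at -78 °C and collapses on work-up to the salicylaldehyde with loss of acetone; the diaryl ketone, flanked by four ortho substituents, should be too shielded to accept hydride from the bulky reagent at this temperature.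

Step 11
Reactants: 18 2-[3-bromo-5-chloro-6-methoxy-2-(methoxymethoxy)-4-methylbenzoyl]-6-hydroxy-4-(methoxymethoxy)-3-(3-methylbut-2-en-1-yl)benzaldehyde
Product: 19 pestalone G, 2-(3-bromo-5-chloro-2-hydroxy-6-methoxy-4-methylbenzoyl)-4,6-dihydroxy-3-(3-methylbut-2-en-1-yl)benzaldehyde
Conditions: HCl (3 M aq.), MeOH/THF, rt
Reagents that add atoms: none
Why: Acid-catalysed acetal cleavage of both MOM ethers through oxocarbenium ions trapped by methanol; dilute acid at room temperature should stay below the threshold for cyclisation of the prenyl group onto the C5' phenol.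

## Compound list

1 | 3-methoxy-5-methylphenol | COc1cc(C)cc(O)c1 | starting material
2 | 4-chloro-3-methoxy-5-methylphenol | COc1cc(O)cc(C)c1Cl | intermediate
3 | 2-chloro-1-methoxy-5-(methoxymethoxy)-3-methylbenzene | COCOc1cc(C)c(Cl)c(OC)c1 | intermediate
4 | methyl chlorooxoacetate | COC(=O)C(=O)Cl | starting material
5 | [3-chloro-2-methoxy-6-(methoxymethoxy)-4-methylphenyl]lithium | [Li]c1c(OC)c(Cl)c(C)cc1OCOC | intermediate
6 | methyl 2-[3-chloro-2-methoxy-6-(methoxymethoxy)-4-methylphenyl]-2-oxoacetate | COC(=O)C(=O)c1c(OC)c(Cl)c(C)cc1OCOC | intermediate
7 | methyl 2-[3-bromo-5-chloro-6-methoxy-2-(methoxymethoxy)-4-methylphenyl]-2-oxoacetate | COC(=O)C(=O)c1c(OC)c(Cl)c(C)c(Br)c1OCOC | intermediate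
8 | 5-methylhex-4-enoic acid | CC(C)=CCCC(=O)O | starting material
9 | 5-methylhex-4-enoyl chloride | CC(C)=CCCC(=O)Cl | intermediate
10 | 2,2,6-trimethyl-4H-1,3-dioxin-4-one | CC1=CC(=O)OC(C)(C)O1 | starting material
11 | lithium dienolate of 10 (lithium 2,2-dimethyl-6-methylidene-6H-1,3-dioxin-4-olate) | C=C1C=C(O[Li])OC(C)(C)O1 | intermediate
12 | 2,2-dimethyl-6-(6-methyl-2-oxohept-5-en-1-yl)-4H-1,3-dioxin-4-one | CC(C)=CCCC(=O)CC1=CC(=O)OC(C)(C)O1 | intermediate
13 | dilithium dianion of 12 (drawn as the bis-enolate) | [Li]OC1=CC(=CC(O[Li])=CCC=C(C)C)OC(C)(C)O1 | intermediate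
14 | 6-{5-[3-bromo-5-chloro-6-methoxy-2-(methoxymethoxy)-4-methylphenyl]-3-(3-methylbut-2-en-1-yl)-2,4,5-trioxopentyl}-2,2-dimethyl-4H-1,3-dioxin-4-one (racemic, enolisable) | CC1(C)OC(=O)C=C(O1)CC(=O)C(CC=C(C)C)C(=O)C(=O)c1c(OC)c(Cl)c(C)c(Br)c1OCOC | intermediate
15 | cyclised aldol carbinol: 5-[3-bromo-5-chloro-6-methoxy-2-(methoxymethoxy)-4-methylbenzoyl]-5-hydroxy-2,2-dimethyl-6-(3-methylbut-2-en-1-yl)-4a,5-dihydro-4H-1,3-benzodioxine-4,7(6H)-dione (racemic mixture of diastereomers) | CC1(C)OC(=O)C2C(O1)=CC(=O)C(CC=C(C)C)C2(O)C(=O)c1c(OC)c(Cl)c(C)c(Br)c1OCOC | intermediate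
16 | 5-[3-bromo-5-chloro-6-methoxy-2-(methoxymethoxy)-4-methylbenzoyl]-7-hydroxy-2,2-dimethyl-6-(3-methylbut-2-en-1-yl)-4H-1,3-benzodioxin-4-one | CC1(C)OC(=O)c2c(O1)cc(O)c(CC=C(C)C)c2C(=O)c1c(OC)c(Cl)c(C)c(Br)c1OCOC | intermediate
17 | 5-[3-bromo-5-chloro-6-methoxy-2-(methoxymethoxy)-4-methylbenzoyl]-7-(methoxymethoxy)-2,2-dimethyl-6-(3-methylbut-2-en-1-yl)-4H-1,3-benzodioxin-4-one | CC1(C)OC(=O)c2c(O1)cc(OCOC)c(CC=C(C)C)c2C(=O)c1c(OC)c(Cl)c(C)c(Br)c1OCOC | intermediate
18 | 2-[3-bromo-5-chloro-6-methoxy-2-(methoxymethoxy)-4-methylbenzoyl]-6-hydroxy-4-(methoxymethoxy)-3-(3-methylbut-2-en-1-yl)benzaldehyde | COCOc1cc(O)c(C=O)c(C(=O)c2c(OC)c(Cl)c(C)c(Br)c2OCOC)c1CC=C(C)C | intermediate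
19 | pestalone G, 2-(3-bromo-5-chloro-2-hydroxy-6-methoxy-4-methylbenzoyl)-4,6-dihydroxy-3-(3-methylbut-2-en-1-yl)benzaldehyde | COc1c(Cl)c(C)c(Br)c(O)c1C(=O)c1c(C=O)c(O)cc(O)c1CC=C(C)C | target

## Step count and least certain steps

Total: 11 steps. Longest linear sequence: 9 steps (steps 1 to 4, then 7 to 11); steps 5 and 6 form the short branch.

**Step 8 (key step).**
- What may go wrong: the enolised tricarbonyl chain may be diverted into closures other than C2' onto C1'. These are addition of the C5' enol oxygen or the C4' carbon to the aryl ketone, and retro-Claisen cleavage between C1' and C6'. The sequence may also stall before or at carbinol 15, because the dioxinone α-carbon is a weak nucleophile and the chain rests as the C6' enolate under amine base.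
- Fallback: 14 is heated with methanol in toluene at 110 °C. Retro-[4+2] loss of acetone gives an acylketene, which methanol traps as the methyl tetraketo ester F1. Its C2' carbon is now a β-keto ester methylene and far more nucleophilic. The classical polyketide aldol-aromatisation (K2CO3, MeOH, rt, then mild acidification) should give the methyl resorcylate F2. Both ring B phenols are capped (NaH, MOMCl, DMF) to give the tris-MOM ester F3. LiAlH4 (THF, 0 °C) reduces ester and ketone to the tris-MOM diol F4. Swern oxidation ((COCl)2, DMSO, CH2Cl2, -78 °C, then Et3N) converts both hydroxyls to alkoxysulfonium salts before base is added, so no free hydroxyl is left to close a lactol, and should give the tris-MOM keto aldehyde F5. The conditions of step 11 then remove all three acetals, and the fallback comes back to the route at 19.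

**Step 7.**
- What may go wrong: the dianion may add to the aryl ketone carbonyl of 7 in place of the ester, or be quenched by proton transfer from the more acidic product, so that conversion stops early.
- Fallback: the acylation is replaced by an aldol addition followed by oxidation. 7 is reduced with LiAlH4 (THF, 0 °C) to the aryl ethanediol F6. Swern oxidation gives the arylglyoxal F7, dried by azeotrope. Dianion 13, made from 12 as in step 7, adds to the aldehyde carbonyl of F7, which is far more reactive than the shielded ketone, to give the hydroxy diketo-dioxinone F8. Dess-Martin periodinane (CH2Cl2, 0 °C) oxidises the secondary alcohol, and the fallback comes back to the route at 14.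

**Step 10.**
- What may go wrong: hydride may be transferred to the diaryl ketone, possibly from the neighbouring aluminium hemiacetal, or the aldehyde level may be reduced further.
- Fallback: full reduction is accepted. 17 is treated with LiAlH4 (THF, 0 °C) to give the phenolic diol F9. The phenol alone is capped (MOMCl, K2CO3, acetone) to give the tris-MOM diol F4. Swern double oxidation gives the tris-MOM keto aldehyde F5, and the conditions of step 11 bring the fallback back to the route at 19.

**Step 1.**
- What may go wrong: chlorination may also occur ortho to the hydroxyl (at C6 or C2) or twice, giving isomers of similar polarity and a loss of material at the start.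
- Fallback: 1 is brominated with n-Bu4NBr3 (CH2Cl2/MeOH, rt), a bulky electrophile that should favour the para position, to give 4-bromo-3-methoxy-5-methylphenol F10. Protection (MOMCl, i-Pr2NEt) gives 2-bromo-1-methoxy-5-(methoxymethoxy)-3-methylbenzene F11. Bromine-lithium exchange (n-BuLi, THF, -78 °C) and quenching with C2Cl6 install chlorine at the same carbon, and the fallback comes back to the route at 3.

## Further compounds

F1 | step 8 | methyl 8-[3-bromo-5-chloro-6-methoxy-2-(methoxymethoxy)-4-methylphenyl]-6-(3-methylbut-2-en-1-yl)-3,5,7,8-tetraoxooctanoate (racemic) | COC(=O)CC(=O)CC(=O)C(CC=C(C)C)C(=O)C(=O)c1c(OC)c(Cl)c(C)c(Br)c1OCOC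
F2 | step 8 | methyl 2-[3-bromo-5-chloro-6-methoxy-2-(methoxymethoxy)-4-methylbenzoyl]-4,6-dihydroxy-3-(3-methylbut-2-en-1-yl)benzoate | COC(=O)c1c(O)cc(O)c(CC=C(C)C)c1C(=O)c1c(OC)c(Cl)c(C)c(Br)c1OCOC
F3 | step 8 | methyl 2-[3-bromo-5-chloro-6-methoxy-2-(methoxymethoxy)-4-methylbenzoyl]-4,6-bis(methoxymethoxy)-3-(3-methylbut-2-en-1-yl)benzoate | COC(=O)c1c(OCOC)cc(OCOC)c(CC=C(C)C)c1C(=O)c1c(OC)c(Cl)c(C)c(Br)c1OCOC
F4 | step 8 | [3-bromo-5-chloro-6-methoxy-2-(methoxymethoxy)-4-methylphenyl][2-(hydroxymethyl)-3,5-bis(methoxymethoxy)-6-(3-methylbut-2-en-1-yl)phenyl]methanol (racemic) | OCc1c(OCOC)cc(OCOC)c(CC=C(C)C)c1C(O)c1c(OC)c(Cl)c(C)c(Br)c1OCOC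
F5 | step 8 | 2-[3-bromo-5-chloro-6-methoxy-2-(methoxymethoxy)-4-methylbenzoyl]-4,6-bis(methoxymethoxy)-3-(3-methylbut-2-en-1-yl)benzaldehyde | O=Cc1c(OCOC)cc(OCOC)c(CC=C(C)C)c1C(=O)c1c(OC)c(Cl)c(C)c(Br)c1OCOC
F6 | step 7 | 1-[3-bromo-5-chloro-6-methoxy-2-(methoxymethoxy)-4-methylphenyl]ethane-1,2-diol (racemic) | OCC(O)c1c(OC)c(Cl)c(C)c(Br)c1OCOC
F7 | step 7 | 2-[3-bromo-5-chloro-6-methoxy-2-(methoxymethoxy)-4-methylphenyl]-2-oxoacetaldehyde | O=CC(=O)c1c(OC)c(Cl)c(C)c(Br)c1OCOC
F8 | step 7 | 6-{5-[3-bromo-5-chloro-6-methoxy-2-(methoxymethoxy)-4-methylphenyl]-4-hydroxy-3-(3-methylbut-2-en-1-yl)-2,5-dioxopentyl}-2,2-dimethyl-4H-1,3-dioxin-4-one (racemic mixture of diastereomers) | CC1(C)OC(=O)C=C(O1)CC(=O)C(CC=C(C)C)C(O)C(=O)c1c(OC)c(Cl)c(C)c(Br)c1OCOC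
F9 | step 10 | [3-bromo-5-chloro-6-methoxy-2-(methoxymethoxy)-4-methylphenyl][3-hydroxy-2-(hydroxymethyl)-5-(methoxymethoxy)-6-(3-methylbut-2-en-1-yl)phenyl]methanol (racemic) | OCc1c(O)cc(OCOC)c(CC=C(C)C)c1C(O)c1c(OC)c(Cl)c(C)c(Br)c1OCOC
F10 | step 1 | 4-bromo-3-methoxy-5-methylphenol | COc1cc(O)cc(C)c1Br
F11 | step 1 | 2-bromo-1-methoxy-5-(methoxymethoxy)-3-methylbenzene | COCOc1cc(C)c(Br)c(OC)c1
A1 | alternative 1 | 2-chloro-3-methylcyclobut-2-en-1-one | CC1=C(Cl)C(=O)C1
A2 | alternative 1 | tert-butyl{1-[2-(1,3-dioxolan-2-yl)-3,5-bis(methoxymethoxy)-6-(3-methylbut-2-en-1-yl)phenyl]-3-methoxyprop-2-yn-1-yloxy}dimethylsilane (racemic) | COC#CC(O[Si](C)(C)C(C)(C)C)c1c(C2OCCO2)c(OCOC)cc(OCOC)c1CC=C(C)C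
A3 | alternative 1 | silylated benzhydrol with ring A complete except for bromine: 2-{(tert-butyldimethylsilyloxy)[2-(1,3-dioxolan-2-yl)-3,5-bis(methoxymethoxy)-6-(3-methylbut-2-en-1-yl)phenyl]methyl}-4-chloro-3-methoxy-5-methylphenol (racemic) | COc1c(Cl)c(C)cc(O)c1C(O[Si](C)(C)C(C)(C)C)c1c(C2OCCO2)c(OCOC)cc(OCOC)c1CC=C(C)C
A4 | alternative 2 | 1-methoxy-7-methyl-1,3-bis(trimethylsilyloxy)octa-1,3,6-triene | COC(O[Si](C)(C)C)=CC(O[Si](C)(C)C)=CCC=C(C)C
A5 | alternative 2 | methyl 4-[3-bromo-5-chloro-6-methoxy-2-(methoxymethoxy)-4-methylphenyl]-4-(tert-butyldimethylsilyloxy)but-2-ynoate (racemic) | COC(=O)C#CC(O[Si](C)(C)C(C)(C)C)c1c(OC)c(Cl)c(C)c(Br)c1OCOC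
A6 | alternative 2 | methyl 2-{[3-bromo-5-chloro-6-methoxy-2-(methoxymethoxy)-4-methylphenyl](tert-butyldimethylsilyloxy)methyl}-4,6-dihydroxy-3-(3-methylbut-2-en-1-yl)benzoate (racemic) | COC(=O)c1c(O)cc(O)c(CC=C(C)C)c1C(O[Si](C)(C)C(C)(C)C)c1c(OC)c(Cl)c(C)c(Br)c1OCOC
A7 | alternative 3 | 1-[3-bromo-5-chloro-6-methoxy-2-(methoxymethoxy)-4-methylphenyl]-3-(3-methylbut-2-en-1-yl)pent-2-ene-1,4-dione | CC(=O)C(CC=C(C)C)=CC(=O)c1c(OC)c(Cl)c(C)c(Br)c1OCOC
A8 | alternative 3 | dimethyl malonate | COC(=O)CC(=O)OC
A9 | alternative 3 | methyl 6-[3-bromo-5-chloro-6-methoxy-2-(methoxymethoxy)-4-methylbenzoyl]-5-(3-methylbut-2-en-1-yl)-2,4-dioxocyclohexane-1-carboxylate (racemic, all-trans) | COC(=O)[C@@H]1C(=O)CC(=O)[C@H](CC=C(C)C)[C@H]1C(=O)c1c(OC)c(Cl)c(C)c(Br)c1OCOC
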